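**Plan**

- Retrosynthesis: the C6–O bond of oxirane ring B is cut first (to a C6 bromide and the C5 alkoxide), then the C6–CH2 bond to the chain (to a C6 enolate and farnesyl bromide), then the C1 carbonyl (to an allylic CH2), and last the C4–O and C5–O bonds together, which leads to ethylbenzene.
- Enabling feature: in ring A (C1 C=O, C2=C3–Et, C4 CHOH, C5 and C6 the oxirane carbons) the C4 hydroxyl and the C5–O bond of ring B are cis on neighbouring carbons beside the ethyl-bearing C3. This is the cis-dihydrodiol pattern of ethylbenzene, with all six ring carbons already present.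
- Forward: ring A is the benzene ring, dearomatised by enzymatic cis-dihydroxylation; C1=C6 is saturated, C1 is oxidised to the enone carbonyl, the chain is joined at C6, and ring B is closed last.
- Stereochemistry: C4 and C5 come from the enzyme; C6 is relayed from C5, because bromine enters anti to the C5 oxygen and is then displaced by that oxygen with inversion.

Key step: step 1

Remark: ring-A numbering of the target is used for all cyclohexenone intermediates; the C6 configuration of 9 is drawn as the expected trans isomer, but it is erased in step 7 and does not matter.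

**Route**

Step 1
Reactants: 1 ethylbenzene
Product: 2 (1S,2R)-3-ethylcyclohexa-3,5-diene-1,2-diol
Conditions: E. coli JM109(pDTG601A) whole cells expressing toluene dioxygenase (IPTG-induced), glucose feed, air, phosphate-buffered mineral medium pH 7, 30 °C, 1 fed as vapour; EtOAc extraction, crystallisation
Reagents that add atoms: dioxygen, O=O
Why: The Rieske non-haem iron dioxygenase activates O2 at its mononuclear iron centre with two electrons from NADH (regenerated by the cells from glucose) and delivers both oxygen atoms suprafacially to C4 and C5 of the arene, so that two C–O bonds form on one face and the ring is dearomatised to the 3,5-diene. The closest known reaction type is the toluene dioxygenase cis-dihydroxylation of monosubstituted benzenes, for which ethylbenzene is an established substrate. No ring is closed, since all six carbons of ring A are already in place. Both new stereocentres are set by the enzyme active site, which binds the alkyl group in a fixed orientation and should give the (1S,2R)-diol, i.e. the C4 and C5 configuration of the target with both oxygens on the face that later carries ring B. The step needs regioselectivity for the ring bond next to ethyl over benzylic hydroxylation and single-face delivery; both rest on the binding mode of a monoalkylbenzene in the enzyme, and any benzylic alcohol should be removed on crystallisation.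

Step 2
Reactants: 2 (1S,2R)-3-ethylcyclohexa-3,5-diene-1,2-diol
Product: 3 (1S,2R)-3-ethylcyclohex-3-ene-1,2-diol
Conditions: KO2CN=NCO2K (2.5 equiv), AcOH (5 equiv), MeOH, 0 °C to rt
Reagents that add atoms: none
Why: Diimide generated in situ transfers H2 in a concerted syn fashion (diimide reduction) to the cis-disubstituted C1=C6 alkene far faster than to the trisubstituted ethyl-bearing C2=C3 alkene; no stereocentre is created, and the diene, which is prone to aromatising dehydration and to Diels–Alder dimerisation once acetalised, is removed before any acid step.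

Step 3
Reactants: 3 (1S,2R)-3-ethylcyclohex-3-ene-1,2-diol; 4 2,2-dimethoxypropane
Product: 5 (3aR,7aS)-4-ethyl-2,2-dimethyl-3a,6,7,7a-tetrahydro-1,3-benzodioxole
Conditions: 4 (3 equiv), p-TsOH·H2O (2 mol%), CH2Cl2, 0 °C to rt; Et3N quench
Reagents that add atoms: none
Why: Acid-catalysed transacetalisation (acetonide formation) closes the dioxolane on the cis-4,5-diol and masks both hydroxyls, in particular the allylic C4–OH, against the oxidant of the next step.

Step 4
Reactants: 5 (3aR,7aS)-4-ethyl-2,2-dimethyl-3a,6,7,7a-tetrahydro-1,3-benzodioxole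
Product: 6 (4R,5S)-3-ethyl-4,5-(isopropylidenedioxy)cyclohex-2-en-1-one
Conditions: Mn(OAc)3·2H2O (10 mol%), t-BuOOH (5 equiv, in decane), 3 Å molecular sieves, EtOAc, rt
Reagents that add atoms: tert-butyl hydroperoxide, CC(C)(C)OO
Why: Radical allylic oxidation (hydrogen abstraction by tert-butylperoxyl, peroxide formation and loss of tert-butanol) is expected at the ring CH2 of C1, the usual site in 1-alkylcyclohexenes, to give the 3-alkylcyclohex-2-enone; the tertiary C4–H is shielded by the ethyl group and the dioxolane, and no stereocentre is touched.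

Step 5
Reactants: 6 (4R,5S)-3-ethyl-4,5-(isopropylidenedioxy)cyclohex-2-en-1-one
Product: 7 (4R,5S)-3-ethyl-4,5-dihydroxycyclohex-2-en-1-one
Conditions: AcOH/H2O (4:1), 40 °C
Reagents that add atoms: none
Why: Mild acid-catalysed acetal hydrolysis frees both hydroxyls without dehydration to ethylhydroquinone; the free C5–OH is what allows the β-oxygen to be carried as a non-leaving lithium alkoxide in the next two steps.

Step 6
Reactants: 7 (4R,5S)-3-ethyl-4,5-dihydroxycyclohex-2-en-1-one; 8 (2E,6E)-farnesyl bromide
Product: 9 (4R,5S,6S)-3-ethyl-4,5-dihydroxy-6-[(2E,6E)-3,7,11-trimethyldodeca-2,6,10-trien-1-yl]cyclohex-2-en-1-one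
Conditions: LiN(i-Pr)2 (3.3 equiv), THF, −78 to −40 °C; DMPU, 8 (1.0 equiv), −78 to −30 °C; AcOH quench at −78 °C
Reagents that add atoms: none
Why: This is a Fráter–Seebach-type alkylation of a β-oxido lithium enolate: with both hydroxyls deprotonated first, the C5 oxygen is a lithium alkoxide that cannot leave by E1cB, kinetic deprotonation at the only enolisable α-carbon (C6) gives the cross-conjugated enolate, and SN2 attack on the primary allylic bromide joins the chain with its E,E geometry intact, anti to the C5 oxido group.

Step 7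
Reactants: 9 (4R,5S,6S)-3-ethyl-4,5-dihydroxy-6-[(2E,6E)-3,7,11-trimethyldodeca-2,6,10-trien-1-yl]cyclohex-2-en-1-one
Product: 10 (4R,5S)-3-ethyl-6-[(2E,6E)-farnesyl]-1,4,5-tris(triethylsilyloxy)cyclohexa-1(6),2-diene (ring-A numbering)
Conditions: LiN(i-Pr)2 (3.5 equiv), THF, −78 to −30 °C; Et3SiCl (4.5 equiv), DMPU, −78 to 0 °C; pentane, filtration, no aqueous work-up
Reagents that add atoms: chlorotriethylsilane, CC[Si](CC)(CC)Cl
Why: The same polyanion logic (as in the second deprotonation of α-alkyl β-hydroxy ester dianions) regenerates the tetrasubstituted C1=C6 enolate by kinetic α′-deprotonation with no leaving group at C5, and O-silylation of the enolate and of both alkoxides (silyl enol ether formation) gives the cross-conjugated dienol ether.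

Step 8
Reactants: 10 (4R,5S)-3-ethyl-6-[(2E,6E)-farnesyl]-1,4,5-tris(triethylsilyloxy)cyclohexa-1(6),2-diene
Product: 11 (4R,5R,6S)-6-bromo-3-ethyl-6-[(2E,6E)-farnesyl]-4,5-bis(triethylsilyloxy)cyclohex-2-en-1-one
Conditions: NBS (1.0 equiv), NaHCO3, THF, −78 °C; cold aqueous Na2S2O3 work-up, used at once
Reagents that add atoms: N-bromosuccinimide, O=C1CCC(=O)N1Br
Why: Electrophilic α-bromination of a silyl enol ether, which is far more nucleophilic than the trisubstituted chain alkenes, should place bromine at C6 from the upper face, because both silyloxy groups lie on the lower face and the pseudoaxial C5–O bond (favoured by allylic strain with the C6 substituent) blocks syn approach; this sets C6 with bromine trans to the C5 oxygen.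

Step 9
Reactants: 11 (4R,5R,6S)-6-bromo-3-ethyl-6-[(2E,6E)-farnesyl]-4,5-bis(triethylsilyloxy)cyclohex-2-en-1-one
Product: 13 (4R,5R,6R)-5,6-epoxy-3-ethyl-4-hydroxy-6-[(2E,6E)-3,7,11-trimethyldodeca-2,6,10-trien-1-yl]cyclohex-2-en-1-one, the target, equally (1R,5R,6R)-4-ethyl-5-hydroxy-1-farnesyl-7-oxabicyclo[4.1.0]hept-3-en-2-one, via bromodiol 12 (not isolated)
Conditions: Bu4NF (2.2 equiv), THF, −20 to 0 °C; then AcOH (1 equiv)
Reagents that add atoms: none
Why: Fluoride cleaves both Si–O bonds, and the C5 alkoxide, antiperiplanar to the C6–Br bond, displaces bromide in a 3-exo-tet intramolecular Williamson (Darzens-type halohydrin) closure with inversion at C6, so ring B can only form cis-fused on the face of the C5 oxygen, cis to the C4 hydroxyl and with farnesyl on the opposite face; the cis C4–OH cannot trigger a Payne rearrangement.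

**Compound list**

1 | ethylbenzene | CCc1ccccc1 | starting material
2 | (1S,2R)-3-ethylcyclohexa-3,5-diene-1,2-diol | CCC1=CC=C[C@H](O)[C@@H]1O | intermediate
3 | (1S,2R)-3-ethylcyclohex-3-ene-1,2-diol | CCC1=CCC[C@H](O)[C@@H]1O | intermediate
4 | 2,2-dimethoxypropane | COC(C)(C)OC | starting material
5 | (3aR,7aS)-4-ethyl-2,2-dimethyl-3a,6,7,7a-tetrahydro-1,3-benzodioxole | CCC1=CCC[C@@H]2OC(C)(C)O[C@H]12 | intermediate
6 | (4R,5S)-3-ethyl-4,5-(isopropylidenedioxy)cyclohex-2-en-1-one | CCC1=CC(=O)C[C@@H]2OC(C)(C)O[C@H]12 | intermediate
7 | (4R,5S)-3-ethyl-4,5-dihydroxycyclohex-2-en-1-one | CCC1=CC(=O)C[C@H](O)[C@@H]1O | intermediate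
8 | (2E,6E)-farnesyl bromide | BrC/C=C(\C)CC/C=C(\C)CCC=C(C)C | starting material
9 | (4R,5S,6S)-3-ethyl-4,5-dihydroxy-6-[(2E,6E)-farnesyl]cyclohex-2-en-1-one | CCC1=CC(=O)[C@@H](C/C=C(\C)CC/C=C(\C)CCC=C(C)C)[C@H](O)[C@@H]1O | intermediate
10 | (4R,5S)-3-ethyl-6-[(2E,6E)-farnesyl]-1,4,5-tris(triethylsilyloxy)cyclohexa-1(6),2-diene | CCC1=CC(O[Si](CC)(CC)CC)=C(C/C=C(\C)CC/C=C(\C)CCC=C(C)C)[C@H](O[Si](CC)(CC)CC)[C@@H]1O[Si](CC)(CC)CC | intermediate
11 | (4R,5R,6S)-6-bromo-3-ethyl-6-[(2E,6E)-farnesyl]-4,5-bis(triethylsilyloxy)cyclohex-2-en-1-one | CCC1=CC(=O)[C@](Br)(C/C=C(\C)CC/C=C(\C)CCC=C(C)C)[C@H](O[Si](CC)(CC)CC)[C@@H]1O[Si](CC)(CC)CC | intermediate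
12 | (4R,5R,6S)-6-bromo-3-ethyl-4,5-dihydroxy-6-[(2E,6E)-farnesyl]cyclohex-2-en-1-one (formed as its C5 alkoxide) | CCC1=CC(=O)[C@](Br)(C/C=C(\C)CC/C=C(\C)CCC=C(C)C)[C@H](O)[C@@H]1O | intermediate
13 | (4R,5R,6R)-5,6-epoxy-3-ethyl-4-hydroxy-6-[(2E,6E)-farnesyl]cyclohex-2-en-1-one | CCC1=CC(=O)[C@]2(C/C=C(\C)CC/C=C(\C)CCC=C(C)C)O[C@@H]2[C@@H]1O | target

**Step count and risks**

Total: 9 steps. Longest linear sequence: 9 steps (1 to 13); 4 and 8 are bought.

Steps most likely to fail:

1. Step 6. The triply lithiated species may aggregate, may be deprotonated at a γ-position instead of C6, or may be O-alkylated at an alkoxide, so that C-alkylation at C6 stays incomplete. The fallback sets out from 6 and keeps the acetonide. The kinetic lithium enolate (LiN(i-Pr)2, 1.1 equiv, THF, −78 °C) is alkylated with 8 in the presence of DMPU at −78 to −60 °C to give (4R,5S,6S)-3-ethyl-6-[(2E,6E)-farnesyl]-4,5-(isopropylidenedioxy)cyclohex-2-en-1-one F4. Here the β-oxygen is a ring alkoxide, a poor leaving group that low temperature and the fast allylic electrophile should keep in place. Hydrolysis of F4 with AcOH/H2O (4:1) at 40 °C returns to the route at 9.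

2. Step 8. Bromine may be delivered to the lower face of C6 (syn to the C5 oxygen, an isomer that cannot close), or NBS may attack the chain alkenes. The fallback sets out from 9 and replaces steps 7 to 9 by one operation, which is less precedented than the main sequence. The polyanion is formed as in step 7 (LiN(i-Pr)2, 3.3 equiv, THF, −78 to −30 °C) and treated with I2 (1.05 equiv) at −78 °C. The β-oxido enolate is iodinated at C6 to the lithium alkoxide of (4R,5R,6S)-3-ethyl-4,5-dihydroxy-6-iodo-6-[(2E,6E)-farnesyl]cyclohex-2-en-1-one F5, which on warming to 0 °C closes in the same flask and rejoins the route at 13. Iodine does not add irreversibly to the chain alkenes, and an iodide formed on the wrong face can revert to the enolate by attack of iodide on iodine while the anti isomer is drained by ring closure. This is the ketone counterpart of the dianion–iodine conversion of β-hydroxy esters into glycidic esters.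

3. Step 4. Hydrogen abstraction may occur at the ethyl CH2 or at C4–H instead of C1–H2, or the product may be over-oxidised. The fallback sets out from 5 and fixes the regiochemistry by a known three-stage transposition:
   - Epoxidation with mCPBA/NaHCO3 in CH2Cl2 gives the 2,3-epoxide of 5 with the oxirane anti to the dioxolane, F1.
   - PhSeNa (from (PhSe)2 and NaBH4, EtOH) opens F1 at the less substituted C2 to the trans β-hydroxy selenide F2.
   - H2O2 oxidises the selenide, and syn elimination of the selenoxide, which can only run towards C1, gives the tertiary allylic alcohol (3aS,4S,7aS)-4-ethyl-2,2-dimethyl-3a,4,7,7a-tetrahydro-1,3-benzodioxol-4-ol F3.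
   - Pyridinium chlorochromate, [C5H5NH][CrO3Cl], in CH2Cl2 effects the Babler–Dauben oxidative transposition of F3 and returns to the route at 6.

**Further compounds**

F1 | step 4 | 2,3-epoxide of 5 (ring-A numbering), oxirane anti to the dioxolane | CC[C@]12O[C@H]1CC[C@@H]3OC(C)(C)O[C@H]23
F2 | step 4 | trans β-hydroxy selenide: C3 tertiary alcohol, C2 phenylselanyl, acetonide retained | CC[C@]1(O)[C@H]([Se]c2ccccc2)CC[C@@H]2OC(C)(C)O[C@H]12
F3 | step 4 | (3aS,4S,7aS)-4-ethyl-2,2-dimethyl-3a,4,7,7a-tetrahydro-1,3-benzodioxol-4-ol | CC[C@]1(O)C=CC[C@@H]2OC(C)(C)O[C@H]12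
F4 | step 6 | (4R,5S,6S)-3-ethyl-6-[(2E,6E)-farnesyl]-4,5-(isopropylidenedioxy)cyclohex-2-en-1-one | CCC1=CC(=O)[C@@H](C/C=C(\C)CC/C=C(\C)CCC=C(C)C)[C@@H]2OC(C)(C)O[C@H]12
F5 | step 8 | (4R,5R,6S)-3-ethyl-4,5-dihydroxy-6-iodo-6-[(2E,6E)-farnesyl]cyclohex-2-en-1-one (as lithium alkoxide) | CCC1=CC(=O)[C@](I)(C/C=C(\C)CC/C=C(\C)CCC=C(C)C)[C@H](O)[C@@H]1O
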